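The runs come from a simulation from invented constants, and the scatter is random.

At 40 h the flasks are read, but a fed flask has not had those hours for the whole of its charge.

| flask | starting material | reagent | remark | time |
|---|---|---|---|---|
| west | 0.21 M | 0.315 M | run made earlier |  |
| south | 0.10 M | 0.315 M | run made earlier |  |
| south-east | 0.16 M | 0.315 M | run made earlier |  |
| amber | 0.21 M | 0.315 M (in portions, 5, over 30 h) | first portion at the start, last at 30 h | 40 h |
| green | 0.21 M | 0.315 M (fed, over 30 h) | all else is in the flask from the start; the feed brings no volume worth counting | 40 h |
| blue | 0.21 M | 0.315 M | everything together at the start | 40 h |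
| violet | 0.21 M (fed, over 30 h) | 0.315 M | all else is in the flask from the start; the feed brings no volume worth counting | 40 h |

| run | time / h | target / % | starting material / % |
|---|---|---|---|
| west | 1.50 | 0.8 | 85.3 |
| west | 5.00 | 3.9 | 82.9 |
| west | 8.00 | 5.8 | 81.3 |
| west | 12.0 | 8.5 | 79.4 |
| west | 20.0 | 14.1 | 74.5 |
| west | 25.0 | 17.7 | 71.5 |
| south | 2.00 | 0.6 | 83.5 |
| south | 3.00 | 2.6 | 83.4 |
| south | 5.00 | 4.0 | 81.7 |
| south | 8.00 | 6.0 | 80.2 |
| south | 15.0 | 11.5 | 75.4 |
| south | 25.0 | 18.4 | 69.9 |
| south-east | 2.00 | 1.1 | 83.4 |
| south-east | 3.00 | 2.5 | 83.6 |
| south-east | 5.00 | 3.8 | 82.2 |
| south-east | 8.00 | 6.2 | 80.4 |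
| south-east | 15.0 | 11.3 | 76.1 |
| south-east | 25.0 | 18.2 | 70.9 |

(each reading ± 0.3 percentage points)

* the flask with the highest amount of target, in percent of the starting material charged ("all alike" if they lie within 1.5 percentage points) (amber / green / blue / violet / all alike)
* final target, as a percentage of the starting material charged, in amber
* final target, as a percentage of the starting material charged, in green
* final target, as a percentage of the starting material charged, in blue
* final target, as a percentage of the starting material charged, in violet

- the numbers in the tables scatter by 0.3 percentage points (one standard deviation)

Which numbers must I know well? The scatter matters little: a reading off by 0.3 percentage points moves my answer by as much, under the margin of 1.5 points. The size of the hidden pool, the starting material missing from both columns, need not be known, because west has blue's charges and I read its target directly. That pool is 13.2% in west and 14.3% in south at 5.00 h, although the charges are 0.21 M and 0.10 M. So I take it to be held by the reagent, present in excess, and I take it as the way to target. Reagent was never varied, so this is my commitment.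

What matters is the hours counted. West's slope is

0.00690 h⁻¹ of the charge,

so counting 25.0 h instead of 40 h shifts a flask by 10 points, more than the margin. With blue as the zero of the scale, withholding either partner should count alike. A steady feed and evenly spaced portions both enter on average at 30 h / 2, which leaves 40 h minus that, 25.0 h, the mean contact time.

So I expect amber, green and violet to stand where west stood at 25.0 h, with 17.7% target. West's slope carried on puts blue near 28.0%.

The forecast differs on amber and green: green leads, with amber 28.8%, green 29.2%, blue 27.5%, violet 18%, on the ground that “withholding reagent leaves more starting material free, so slightly more target”.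

    adduct → target (k = 1.60 × 10⁻⁵ s⁻¹)
    starting material + reagent ⇌ adduct (K = 0.580 M⁻¹, k = 7.80 × 10⁻⁴ M⁻¹ s⁻¹)

Blue is highest at 25.9%, with amber at 17.8%. In blue, starting material and reagent turned into adduct with a forward half-life of 0.78 h as charged, and adduct, at 11.2% after 20.0 h and 9.03% after 40.0 h, turned into target with a half-life of 12 h. In green, adduct grew with the feed to 11.7% at 30.0 h while target reached 11.3%, and the flask ended at 17.8%, close to west's reading at a mean contact time of 25.0 h. Violet, fed the other partner over the same hours, ended at 17.5%.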